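(The constants used here are invented, and the outcome is calculated.)

The pitfall in this flask is to apply the balance of the second step to the D charged, when that balance shares out the D that has reacted.

    D + L → D.L (k1 = 345 M⁻¹ s⁻¹)
    D.L ⇌ Q (K2 = 5.3, k2 = 0.0466 s⁻¹)

D 1.0 mM; L 1.10 mM; time 50 min

1. which holds at 50 min: what has brought the reaction to rest, or that it has not come to rest (it is still moving / forward and back rates have come level / all of D has reacted / L has run out first)
2. how much of the D has reacted by 50 min
3. how much D.L there is at 50 min, in percent of the D charged
4. how much Q there is at 50 min, in percent of the D charged
5. amount of D.L if the flask were left three thousand times as long, in percent of the D charged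

- the reaction counts as stopped when no species that holds the D changes by six tenths of a point or more over the second half of the time
- run time (flask): 50 min

I follow the flask in slow motion. In the first instants c_D and c_L stand at their charges, the first step makes D.L at 0.380 mM s⁻¹, and no Q exists yet. I set two time constants side by side for this stage, the life of D against the charged L and the relaxation of D.L and Q through the second step:

τ_a = 1/(345 M⁻¹ s⁻¹ × 1.10 mM) = 2.64 s

τ_b = 1/(0.0466 s⁻¹ × (1 + 1/5.3)) = 18.1 s

The first is shorter than the second, so D.L runs ahead of Q at the start.

In the middle c_D and c_L fall together and the first step slows, so the second step catches up and brings c_Q/c_D.L towards 5.3. What I carry forward is the link share, the fraction of the reacted D that stands as D.L once the second step has relaxed: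

f = 1/(1 + 5.3) = 0.159

For the end I go round twice. In the first round D reacts away and leaves an excess of L of 0.100 mM. In the second round I put that excess back as the L the last D meets, which makes the tail pseudo-first-order:

τ_c = 1/(345 M⁻¹ s⁻¹ × 0.100 mM) = 29.0 s

The run lasts 104 of these, so I expect 100 % of D reacted, with D, the limiting reagent, consumed. Since τ_b is far shorter than the run, the link share applies to that reacted D: D.L 15.9 %, Q 84.1 %, and D.L after the long wait 15.9 %.

The forecast says all of D has reacted, with 100 % reacted, 15.9 % as D.L, 84.1 % as Q and 15.9 % as D.L after the long wait, holding that “D's exhaustion is what stops net reaction”. My reckoning stands with it, and its short form is the two lines for τ_c and f.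

The flask gives all of D has reacted: 100 % reacted, 15.9 % as D.L, 84.1 % as Q, and 15.9 % as D.L after the long wait. In this flask D.L stands at 15.9 % after 10.0 min and at 15.9 % after 500 min. In a neighbour flask, the same but with 0.66 mM of L, 0 % of the charged L is left at 50.0 min and 34.0 % of the D stands unreacted, so 66.0 % of the D has reacted. The link share of that is 10.5 %, and the neighbour flask holds 10.5 % as D.L.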